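## Retrosynthetic overview

1. Pieces: ring A from methoxyhydroquinone 1; C3–C4 with the 3-OMe from methoxyacetic acid 2 (Friedel–Crafts C-acylation gives ketone 3); ring B plus C2 from 2,3,4-trimethoxybenzoyl chloride 4.
2. C2–C3 bond: Claisen-type C-acylation of the enolate of 3 with 4 gives the open-chain hydroquinone 1,3-diketone 5.
3. Key disconnection O1–C8a (aryl C–O bond): 5 is oxidised to acylquinone 6, whose enol oxygen closes ring C by 6-endo oxa-Michael addition. Re-aromatisation leaves the 5-OH and 8-OH in place without protecting groups. Over-oxidised flavonequinone 7 is reduced back in the same pot to target 8.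
4. Ring order: rings A and B are bought as benzene rings; ring C (the pyranone) is the only ring built, and it is built last.

Assumption: the target has no stereocentre and is achiral, so no enantiocontrol is needed; the only stereocentre on the way (the CH(OMe) carbon of 5 and 6) is labile, racemic and destroyed in step 3.
Assumption: 2,3,4-trimethoxybenzoyl chloride 4 is bought as a catalogue chemical.

## Route

Step 1
Reactants: 1 methoxyhydroquinone (2-methoxybenzene-1,4-diol); 2 methoxyacetic acid
Product: 3 1-(2,5-dihydroxy-4-methoxyphenyl)-2-methoxyethan-1-one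
Conditions: BF3·OEt2 (neat, 4 equiv), N2, 85 °C, 2 h; then ice-water
Reagents that add atoms: none
Why: BF3-promoted Friedel–Crafts C-acylation (aryl ester formation and Fries-type migration) goes to the one ring position of 1 that is para to the methoxy group and ortho to a hydroxyl, and the product is held as a deactivated BF2 chelate of the ortho-hydroxy ketone, which stops a second acylation; no stereocentre is formed.

Step 2
Reactants: 3 1-(2,5-dihydroxy-4-methoxyphenyl)-2-methoxyethan-1-one; 4 2,3,4-trimethoxybenzoyl chloride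
Product: 5 1-(2,5-dihydroxy-4-methoxyphenyl)-2-methoxy-3-(2,3,4-trimethoxyphenyl)propane-1,3-dione
Conditions: LiN(SiMe3)2 (4.2 equiv), THF, Ar, −78 to −10 °C; then 4 (1.05 equiv), −78 °C to rt; cold 1 M HCl to pH 4
Reagents that add atoms: none
Why: Direct Claisen-type C-acylation of a polylithiated hydroxyacetophenone: the aggregated lithium phenoxides are poor O-nucleophiles at −78 °C while the α-methoxy enolate carbon attacks 4, and the fourth equivalent of base stores the more acidic 1,3-diketone as its enolate; the new CH(OMe) centre is a racemic, freely enolising β-dicarbonyl position, and the cold weakly acidic work-up with immediate use avoids acid cyclodehydration through the 2-OH to the isomeric 6-hydroxyflavone.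

Step 3
Reactants: 5 1-(2,5-dihydroxy-4-methoxyphenyl)-2-methoxy-3-(2,3,4-trimethoxyphenyl)propane-1,3-dione
Product: 8 5,8-dihydroxy-3,7,2',3',4'-pentamethoxyflavone, via acylquinone 6 (not isolated), via flavonequinone 7 (not isolated)
Conditions: Ag2O (3.0 equiv), NaOAc (20 mol%), 4 Å MS, CH2Cl2–MeCN 4:1 (0.02 M), rt, dark; then aq. Na2S2O4, EtOAc
Reagents that add atoms: none
Why: Proposed new method: a dehydrogenative 6-endo oxa-Michael ring closure of a 2,5-dihydroxyphenyl 1,3-diketone, not shown so far as a flavone synthesis; Ag2O oxidises the hydroquinone to acylquinone 6, in which the ring carbon next to the acyl group (future C8a) is the β-carbon of both the exocyclic ketone and the C5 quinone carbonyl and is the only electrophilic ring carbon the diketone enol oxygen can reach through a six-membered transition state, so acetate-assisted O-attack and tautomerisation forge O1–C8a and give the aromatic 5,8-diol, which is more electron-rich than 5 and is therefore deliberately driven on to quinone 7 by the excess oxidant and brought back by Na2S2O4; the ordinary cyclodehydration through the 2-OH is shut off once that oxygen is a quinone carbonyl, and the closest known reaction types are conjugate additions of O-, N- and S-nucleophiles at C3 of 2-acyl-1,4-benzoquinones, the quinone-mediated oxidative ring closure of 2-hydroxyaryl hydroquinonyl ketones to hydroxyxanthones and the oxa-Michael closure of 2'-hydroxychalcones to flavanones; no stereocentre remains.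

## Compound list

1 | methoxyhydroquinone (2-methoxybenzene-1,4-diol) | COc1cc(O)ccc1O | starting material
2 | methoxyacetic acid | COCC(=O)O | starting material
3 | 1-(2,5-dihydroxy-4-methoxyphenyl)-2-methoxyethan-1-one | COCC(=O)c1cc(O)c(OC)cc1O | intermediate
4 | 2,3,4-trimethoxybenzoyl chloride | COc1ccc(C(Cl)=O)c(OC)c1OC | starting material
5 | 1-(2,5-dihydroxy-4-methoxyphenyl)-2-methoxy-3-(2,3,4-trimethoxyphenyl)propane-1,3-dione (racemic at the labile C2, keto/enol mixture) | COc1ccc(C(=O)C(OC)C(=O)c2cc(O)c(OC)cc2O)c(OC)c1OC | intermediate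
6 | 2-methoxy-5-[2-methoxy-3-oxo-3-(2,3,4-trimethoxyphenyl)propanoyl]cyclohexa-2,5-diene-1,4-dione (acylquinone, racemic at the labile CH(OMe)) | COC1=CC(=O)C(C(=O)C(OC)C(=O)c2ccc(OC)c(OC)c2OC)=CC1=O | intermediate
7 | 3,7-dimethoxy-2-(2,3,4-trimethoxyphenyl)-4H-chromene-4,5,8-trione (flavone-5,8-quinone) | COC1=CC(=O)C2=C(OC(c3ccc(OC)c(OC)c3OC)=C(OC)C2=O)C1=O | intermediate
8 | 5,8-dihydroxy-3,7-dimethoxy-2-(2,3,4-trimethoxyphenyl)-4H-chromen-4-one (5,8-dihydroxy-3,7,2',3',4'-pentamethoxyflavone, achiral) | COc1ccc(-c2oc3c(O)c(OC)cc(O)c3c(=O)c2OC)c(OC)c1OC | target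

## Step count and risk

Total step count: 3. Longest linear sequence: 3 steps (1 → 3 → 5 → 8).

The three steps most likely to fail, most risky first:

**Step 3 (proposed new oxidative ring closure).** Risks: intermolecular C-attack of the enol on the quinone, oxidation of the enol, or the acylquinone not closing. The fallback uses only known chemistry, sets out from 2 and 4, and returns at 8. Bought phloroglucinol is C-acylated with 2 in BF3·OEt2 at 80 °C to 2-methoxy-1-(2,4,6-trihydroxyphenyl)ethan-1-one F1. Its polylithiated form (LiN(SiMe3)2, 5 equiv, THF, −78 °C) is C-acylated with 4 to 2-methoxy-1-(2,4,6-trihydroxyphenyl)-3-(2,3,4-trimethoxyphenyl)propane-1,3-dione F2. Cyclodehydration (cat. H2SO4, AcOH, 95 °C) gives 5,7-dihydroxy-3-methoxy-2-(2,3,4-trimethoxyphenyl)-4H-chromen-4-one F3. Me2SO4 (1.05 equiv), K2CO3, acetone methylates only the non-chelated 7-OH to 5-hydroxy-3,7-dimethoxy-2-(2,3,4-trimethoxyphenyl)-4H-chromen-4-one F4. Elbs persulfate oxidation (K2S2O8, aq. KOH–pyridine, 0 °C to rt) oxygenates para to the 5-OH to give potassium 5-hydroxy-3,7-dimethoxy-4-oxo-2-(2,3,4-trimethoxyphenyl)-4H-chromen-8-yl sulfate F5. Hot aq. HCl/Na2SO3 hydrolyses the sulfate to 8. This is the classical route: five operations, with a typically low-yielding Elbs step.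

**Step 2 (C-acylation with two free phenols).** Risks: O-aroylation of the non-chelated 5-phenoxide, or air oxidation of the polyanion. The fallback sets out from 3 (with 4) and returns at 5, replacing direct C-acylation by O-acylation and intramolecular acyl transfer. Compound 3 is bis-O-aroylated with 4 (2.2 equiv, pyridine, DMAP, CH2Cl2) to 2-methoxy-5-(2-methoxyacetyl)-1,4-phenylene bis(2,3,4-trimethoxybenzoate) F6. Baker–Venkataraman rearrangement (KOt-Bu, THF, 0 °C) moves the ortho aroyl group to carbon, giving 4-hydroxy-2-methoxy-5-[2-methoxy-3-oxo-3-(2,3,4-trimethoxyphenyl)propanoyl]phenyl 2,3,4-trimethoxybenzoate F7. Methanolysis of the remaining aryl ester (K2CO3, MeOH, rt) then gives 5.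

**Step 1 (acylation of an oxidation-prone hydroquinone).** Risks: tarring, diacylation, or a sluggish reaction with the chelating α-methoxy acid. The fallback sets out from 2 and returns at 3, introducing the para oxygen after the acylation instead of before. Bought 3-methoxyphenol is acylated with 2 in BF3·OEt2 (80 °C, ortho to OH by chelation) to 1-(2-hydroxy-4-methoxyphenyl)-2-methoxyethan-1-one F8. Elbs persulfate oxidation (K2S2O8, aq. KOH, 0 °C to rt) oxygenates para to the phenol to give potassium 4-hydroxy-2-methoxy-5-(2-methoxyacetyl)phenyl sulfate F9. Hot aq. HCl hydrolyses the sulfate to 3.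

## Further compounds

F1 | step 3 | 2-methoxy-1-(2,4,6-trihydroxyphenyl)ethan-1-one | COCC(=O)c1c(O)cc(O)cc1O
F2 | step 3 | 2-methoxy-1-(2,4,6-trihydroxyphenyl)-3-(2,3,4-trimethoxyphenyl)propane-1,3-dione (racemic at the labile C2) | COc1ccc(C(=O)C(OC)C(=O)c2c(O)cc(O)cc2O)c(OC)c1OC
F3 | step 3 | 5,7-dihydroxy-3-methoxy-2-(2,3,4-trimethoxyphenyl)-4H-chromen-4-one | COc1ccc(-c2oc3cc(O)cc(O)c3c(=O)c2OC)c(OC)c1OC
F4 | step 3 | 5-hydroxy-3,7-dimethoxy-2-(2,3,4-trimethoxyphenyl)-4H-chromen-4-one | COc1ccc(-c2oc3cc(OC)cc(O)c3c(=O)c2OC)c(OC)c1OC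
F5 | step 3 | potassium 5-hydroxy-3,7-dimethoxy-4-oxo-2-(2,3,4-trimethoxyphenyl)-4H-chromen-8-yl sulfate | COc1ccc(-c2oc3c(OS(=O)(=O)[O-])c(OC)cc(O)c3c(=O)c2OC)c(OC)c1OC.[K+]
F6 | step 2 | 2-methoxy-5-(2-methoxyacetyl)-1,4-phenylene bis(2,3,4-trimethoxybenzoate) | COCC(=O)c1cc(OC(=O)c2ccc(OC)c(OC)c2OC)c(OC)cc1OC(=O)c1ccc(OC)c(OC)c1OC
F7 | step 2 | 4-hydroxy-2-methoxy-5-[2-methoxy-3-oxo-3-(2,3,4-trimethoxyphenyl)propanoyl]phenyl 2,3,4-trimethoxybenzoate (racemic at the labile CH(OMe)) | COc1ccc(C(=O)C(OC)C(=O)c2cc(OC(=O)c3ccc(OC)c(OC)c3OC)c(OC)cc2O)c(OC)c1OC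
F8 | step 1 | 1-(2-hydroxy-4-methoxyphenyl)-2-methoxyethan-1-one | COCC(=O)c1ccc(OC)cc1O
F9 | step 1 | potassium 4-hydroxy-2-methoxy-5-(2-methoxyacetyl)phenyl sulfate | COCC(=O)c1cc(OS(=O)(=O)[O-])c(OC)cc1O.[K+]
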